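The constants are assumed.

Two questions are asked of this flask, and the second one I can reckon by hand.

free monomer 0.050 M; initiator 2.1 mM; time 12 h

- average number of monomer units in a chain (chains begun, living or dead) at 12 h
- part of the free monomer that has reacted at 12 h

    free monomer + initiator → living end + monomer in chains (k1 = 55.5 /M/h)
    free monomer + living end → monomer in chains + living end, rate k2*[living end]*[free monomer] (k2 = 157 /M/h)
    monomer in chains + living end → free monomer + living end, rate k3*[living end] as long as [monomer in chains] is above zero (k3 = 0.604 /h)
    2 initiator → spent initiator (k4 = 87.2 /M/h)
    free monomer → uncatalysed product (k5 = 0.552 /h)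

- two of one species on the left: rate k times its square, two consumed each time
- the average divides the monomer in chains by the number of chains begun, living and dead together
- run time (flask): 12 h

I turn the second question round: what would the numbers have to be for much free monomer, F, to remain? Let L be the living ends. Free monomer goes by growth at p·L·F, with p = 157 /M/h, and by uncatalysed loss at u·F, with u = 0.552 /h. Monomer in chains returns it at d·L, with d = 0.604 /h. I leave out initiation, because its half-life on free monomer, 5.9 h even with initiator held at its charge, is longer than the 1.3 h of uncatalysed loss. At the start, initiator goes to living ends 7.6 times faster than it spends itself, so I hold L at the initiator charge. The balance is then pseudo-first-order and integrates, with F₀ the free monomer charged: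

F(t) = F\* + (F₀ − F\*)·exp(−λt), with λ = p·L + u

F\* = d·L/(p·L + u) = 1.44 mM

I call F\* the floor: the level at which monomer in chains returns free monomer as fast as it goes, for as long as monomer in chains remains.

The opposite outcome needs a high floor or a short run. But F\* stays below d/p = 3.85 mM, which is less than the charge, and 1/λ = 1.13 h is shorter than the run. So I commit to c = 1 − F\*/F₀ = 97.1%; chain length I do not reckon.

The forecast gives 3.6 units per chain and 97.3% reacted, where my figure is 97.1%, with free monomer pulled “down to the depropagation balance”.

The simulation gives 3.47 units per chain and 97.3% reacted.

My floor is 2.88% of the charge, and this flask holds 2.72% free monomer at 12.0 h. The neighbouring flask is charged with 0.0013 M of initiator, so its floor is 1.04 mM, or 2.08% of the charge, which gives c = 97.9%. That neighbouring flask ends with 2.00% free monomer, 98.0% reacted and 3.99 units per chain.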